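**Retrosynthetic overview**
1. Numbering: ring C14(H)–C1H2–C2=C3(Me)–C4–C5–C6=C7(CH2OH)–C8–C9–C10=C11(Me)–C12–C13–(C14). Side chain C15(Me)=C16–C17–C18=C19Me2.
2. Feature: the 14-membered carbocycle has one stereocentre, the ring methine C14. It has no heteroatom handle, but it is allylic to the exocyclic C15=C16 olefin. A temporary C16–O stereocentre can therefore be exchanged for C14 in a [3,3] shift that also makes C13–C14 and the E olefin.
3. Disconnections (retro): CH2OH from the ester; C6=C7 by intramolecular HWE; C11–C12 by alkylzinc/alkenyl iodide coupling; C13–C14 by Eschenmoser–Claisen rearrangement; C1–C2 by Pd allyl–alkenyl coupling; C16–C17 by linear prenylation of a C5 enal.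
4. Order: first an acyclic three-armed hub (amide at C12, acetal at C6, finished side chain), then the C7–C11 arm. The only ring, the 14-membered one, is closed last at C6=C7.

Key step: step 8

Assumption: the phosphonate-bearing carbon C7 in 29, 34 and 35 is carried as a mixture of epimers. It becomes sp2 in step 16, so it is not treated as a stereocentre.

**Step 1**
Reactants: 1 (2E)-4-acetoxy-2-methylbut-2-enal; 2 prenyl chloride
Product: 4 rac-(2E)-4-hydroxy-3,7-dimethylocta-2,6-dien-1-yl acetate, via prenylbarium chloride 3 (not isolated)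
Conditions: Li, biphenyl, BaI2, THF, rt; 2, −78 °C; 1 (ca. 0.9 equiv to reagent), −78 °C; aq NH4Cl
Reagents that add atoms: none
Why: Allylbarium carbonyl addition: at −78 °C prenylbarium chloride keeps its primary C–Ba bond and attacks aldehydes 1,2 through that unsubstituted α-carbon, so the linear C16–C17 bond should form; with about one equivalent of reagent the aldehyde should be consumed before the acetate is touched, and the racemic carbinol centre is erased in step 2.

**Step 2**
Reactants: 4 rac-(2E)-4-hydroxy-3,7-dimethylocta-2,6-dien-1-yl acetate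
Product: 5 (2E)-3,7-dimethyl-4-oxoocta-2,6-dien-1-yl acetate
Conditions: activated MnO2 (excess), CH2Cl2, rt
Reagents that add atoms: none
Why: Allylic alcohol oxidation with activated MnO2 is neutral and heterogeneous, so the acetate should persist and the C18=C19 olefin should not move into conjugation with the new ketone.

**Step 3**
Reactants: 5 (2E)-3,7-dimethyl-4-oxoocta-2,6-dien-1-yl acetate
Product: 6 (2E,4S)-4-hydroxy-3,7-dimethylocta-2,6-dien-1-yl acetate
Conditions: (R)-2-methyl-CBS-oxazaborolidine (0.2 equiv), catecholborane, toluene, −78 °C; MeOH, then NaHCO3 wash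
Reagents that add atoms: none
Why: Corey–Bakshi–Shibata reduction: the α-methylalkenyl residue acts as the large group and the C17 methylene as the small one, so the (R)-catalyst should direct hydride to the face giving the (S)-carbinol at C16 (sense and ee to be confirmed by Mosher ester analysis before going on), and catecholborane at −78 °C should spare the acetate and the trisubstituted olefins.

**Step 4**
Reactants: 6 (2E,4S)-4-hydroxy-3,7-dimethylocta-2,6-dien-1-yl acetate
Product: 7 (2E,4S)-3,7-dimethyl-4-(triethylsilyloxy)octa-2,6-dien-1-yl acetate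
Conditions: TESCl, imidazole, CH2Cl2, 0 °C
Reagents that add atoms: chlorotriethylsilane CC[Si](Cl)(CC)CC
Why: Standard silylation of a secondary alcohol masks the O–H that would otherwise protonate the alkenylzinc reagent of step 6, and it does not touch the stereocentre.

**Step 5**
Reactants: 8 2-(2-bromoethyl)-1,3-dioxolane; 9 propyne
Product: 12 2-[(3Z)-4-iodo-3-methylbut-3-en-1-yl]-1,3-dioxolane, via Grignard reagent 10 (not isolated), via (Z)-alkenylcopper 11 (not isolated)
Conditions: Mg, THF, 25–30 °C; CuBr·SMe2, Et2O–Me2S, −45 °C; 9, −25 °C; I2, −78 to 0 °C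
Reagents that add atoms: iodine II
Why: Grignard formation followed by syn-carbocupration of a terminal alkyne (Normant type): the alkyl group adds to the internal carbon and copper to the terminal carbon on the same side, and iodinolysis with retention places iodine cis to C4, which is the Z geometry needed at C2=C3.

**Step 6**
Reactants: 12 2-[(3Z)-4-iodo-3-methylbut-3-en-1-yl]-1,3-dioxolane; 7 (2E,4S)-3,7-dimethyl-4-(triethylsilyloxy)octa-2,6-dien-1-yl acetate
Product: 15 {[(5S,6E,9Z)-12-(1,3-dioxolan-2-yl)-2,6,10-trimethyldodeca-2,6,9-trien-5-yl]oxy}triethylsilane, via (Z)-alkenyllithium 13 (not isolated), via (Z)-alkenylzinc chloride 14 (not isolated)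
Conditions: 12, t-BuLi (2 equiv), Et2O, −78 °C; ZnCl2, THF, −78 to 0 °C; 7, Pd(PPh3)4 (5 mol %), THF, rt
Reagents that add atoms: none
Why: Negishi-type Pd-catalysed allyl–alkenyl coupling: iodine–lithium exchange and transmetalation to zinc keep the Z geometry, the primary allylic acetate gives a π-allyl complex of the geranyl substitution pattern that holds its E geometry, and reductive elimination should occur at the unhindered CH2 terminus C1 rather than at the fully substituted C15.

**Step 7**
Reactants: 15 triethylsilyl ether of the skipped dienol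
Product: 16 (5S,6E,9Z)-12-(1,3-dioxolan-2-yl)-2,6,10-trimethyldodeca-2,6,9-trien-5-ol
Conditions: TBAF, THF, 0 °C
Reagents that add atoms: none
Why: Fluoride cleavage of a triethylsilyl ether is non-acidic, so the dioxolane and the skipped diene should be unaffected and the C16 configuration retained.

**Step 8**
Reactants: 16 (5S,6E,9Z)-12-(1,3-dioxolan-2-yl)-2,6,10-trimethyldodeca-2,6,9-trien-5-ol; 17 N,N-dimethylacetamide dimethyl acetal
Product: 20 (3S,4E)-3-[(2Z)-5-(1,3-dioxolan-2-yl)-3-methylpent-2-en-1-yl]-N,N,4,8-tetramethylnona-4,7-dienamide, via mixed amide acetal 18 (not isolated), via ketene N,O-acetal 19 (not isolated)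
Conditions: 17 (4 equiv), xylene, 130 °C, MeOH distilled off
Reagents that add atoms: none
Why: Alcohol 16 displaces one methoxy group of 17 to give 18, which loses methanol to the ketene N,O-acetal 19; 19 then undergoes a concerted [3,3]-sigmatropic shift (Eschenmoser–Claisen rearrangement, the amide acetal variant of the Claisen rearrangement) that forms C13–C14, breaks C16–O and moves the olefin from C14=C15 to C15=C16. No ring is closed, since the six-membered array exists only in the transition state. The new stereocentre C14 is controlled by the C16 carbinol: the new bond grows on the face of the allyl unit from which the oxygen departs, so the (S)-carbinol with an E C14=C15 olefin should give the arrangement that is 14R in the target (S by CIP in 20, where C13 outranks C1). The step needs complete suprafacial transfer and E geometry at C15=C16; both rest on the chair that places the C17 methylene equatorial, because the axial alternative runs into the dimethylamino group, and on the geometric purity of the C14=C15 olefin inherited from 1. The medium is neutral, so the dioxolane and the skipped dienes should survive, and C14=C15 is the only olefin allylic to the oxygen, so there is no regiochemical alternative.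

**Step 9**
Reactants: 20 hub amide
Product: 21 (3S,4E)-3-[(2Z)-5-(1,3-dioxolan-2-yl)-3-methylpent-2-en-1-yl]-4,8-dimethylnona-4,7-dien-1-ol
Conditions: BH3·NH3, LDA, THF, 0 °C to rt (lithium amidotrihydroborate); 20, 0 °C to rt; aq NH4Cl
Reagents that add atoms: none
Why: Reduction of a tertiary amide with lithium amidotrihydroborate proceeds with C–N cleavage and further reduction of the aldehyde stage, so the primary alcohol rather than the amine should result, and the acetal, the olefins and the non-acidic stereocentre C14 are left alone.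

**Step 10**
Reactants: 21 hub alcohol
Product: 22 2-[(3Z,6S,7E)-6-(2-iodoethyl)-3,7,11-trimethyldodeca-3,7,10-trien-1-yl]-1,3-dioxolane
Conditions: I2, PPh3, imidazole, CH2Cl2, 0 °C to rt
Reagents that add atoms: iodine II
Why: Appel iodination converts the primary alcohol by SN2 displacement of the oxyphosphonium ion, and imidazole buffers the medium so the dioxolane should stay intact.

**Step 11**
Reactants: 23 pent-3-yn-1-ol
Product: 25 (3E)-4-iodopent-3-en-1-ol, via (E)-alkenylzirconocene 24 (not isolated)
Conditions: Cp2Zr(H)Cl (2.5–3 equiv), THF, rt to 40 °C; I2, 0 °C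
Reagents that add atoms: iodine II
Why: Hydrozirconation–iodination: after the first equivalent is spent on the O–H, syn addition of Zr–H and equilibration by excess reagent should place zirconium on the less hindered, methyl-bearing carbon C11, and iodinolysis with retention gives the E iodide with C9 cis to the methyl group.

**Step 12**
Reactants: 25 (3E)-4-iodopent-3-en-1-ol
Product: 26 (2E)-2,5-diiodopent-2-ene
Conditions: I2, PPh3, imidazole, CH2Cl2, 0 °C
Reagents that add atoms: iodine II
Why: Appel iodination of the primary alcohol is an SN2 process that does not affect the alkenyl iodide or its geometry.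

**Step 13**
Reactants: 26 (2E)-2,5-diiodopent-2-ene; 27 triethyl phosphonoacetate
Product: 29 ethyl (5E)-2-(diethoxyphosphoryl)-6-iodohept-5-enoate, via sodio phosphonoacetate 28 (not isolated)
Conditions: 27 (1.5 equiv), NaH, THF–DMF, 0 °C; 26, 50 °C
Reagents that add atoms: none
Why: SN2 alkylation of a stabilised phosphonoacetate carbanion takes place only at the primary sp3 iodide because the alkenyl iodide is inert to substitution, and the excess of 27 limits double alkylation.

**Step 14**
Reactants: 22 hub iodide; 29 ethyl (5E)-2-(diethoxyphosphoryl)-6-iodohept-5-enoate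
Product: 34 ethyl (5E,9R,10E)-2-(diethoxyphosphoryl)-9-[(2Z)-5-(1,3-dioxolan-2-yl)-3-methylpent-2-en-1-yl]-6,10,14-trimethylpentadeca-5,10,13-trienoate, via alkyllithium 30 (not isolated), via alkylzinc chloride 31 (not isolated), via sodio phosphonate 32 (not isolated), via coupled sodio phosphonate 33 (not isolated)
Conditions: 22, t-BuLi (2.1 equiv), Et2O–pentane, −78 °C; ZnCl2, THF, −78 to 0 °C; second flask: 29, NaH (1.0 equiv), THF, 0 °C; combine, PdCl2(dppf) (5 mol %), THF, rt; aq NH4Cl
Reagents that add atoms: none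
Why: Negishi sp3–sp2 coupling: iodine–lithium exchange on the primary iodide at −78 °C should outrun 5-exo carbolithiation of the trisubstituted C2=C3 olefin, zinc tames the carbanion, the bidentate dppf ligand favours reductive elimination over β-hydride loss so that C11–C12 forms with retention of the E geometry, and converting 29 to its inert sodium salt first removes the one acidic C–H that could protonate the organozinc.

**Step 15**
Reactants: 34 coupled phosphonate acetal
Product: 35 ethyl (5E,9R,10E)-2-(diethoxyphosphoryl)-6,10,14-trimethyl-9-[(2Z)-3-methyl-6-oxohex-2-en-1-yl]pentadeca-5,10,13-trienoate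
Conditions: PPTS (0.3 equiv), acetone–H2O, 55 °C
Reagents that add atoms: water O
Why: Mild acid-catalysed acetal hydrolysis frees the C6 aldehyde; the esters and trisubstituted olefins tolerate PPTS, and the only cationic closure available to the C2=C3 olefin would be a disfavoured 5-endo process.

**Step 16**
Reactants: 35 seco aldehyde phosphonate
Product: 36 ethyl (1E,5Z,8R,11E)-5,11-dimethyl-8-[(2E)-6-methylhepta-2,5-dien-2-yl]cyclotetradeca-1,5,11-triene-1-carboxylate
Conditions: LiCl (excess), DBU, MeCN, rt, syringe-pump addition of 35 to ca. 1 mM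
Reagents that add atoms: none
Why: Intramolecular Horner–Wadsworth–Emmons olefination under Masamune–Roush conditions: lithium chelation lets the weak base DBU form the phosphonate anion beside an enolisable aldehyde, high dilution favours 14-membered ring closure, and reversible addition should lead to the E-2-alkyl-2-enoate, in which C5 is trans to the ester and cis to C8 as the target requires.

**Step 17**
Reactants: 36 macrocyclic ethyl ester
Product: 37 [(1E,5Z,8R,11E)-5,11-dimethyl-8-[(2E)-6-methylhepta-2,5-dien-2-yl]cyclotetradeca-1,5,11-trien-1-yl]methanol (CNP0355114.1)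
Conditions: DIBAL-H (3 equiv), CH2Cl2, −78 to 0 °C; Rochelle salt
Reagents that add atoms: none
Why: DIBAL-H reduces an α,β-unsaturated ester in 1,2-fashion to the allylic alcohol without touching the isolated olefins, their geometries or C14.

**Compound list**
1 | (2E)-4-acetoxy-2-methylbut-2-enal | CC(=O)OC/C=C(\C)C=O | starting material
2 | prenyl chloride (1-chloro-3-methylbut-2-ene) | CC(C)=CCCl | starting material
3 | prenylbarium chloride | CC(C)=CC[Ba]Cl | intermediate
4 | rac-(2E)-4-hydroxy-3,7-dimethylocta-2,6-dien-1-yl acetate | CC(C)=CCC(O)/C(C)=C/COC(C)=O | intermediate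
5 | (2E)-3,7-dimethyl-4-oxoocta-2,6-dien-1-yl acetate | CC(C)=CCC(=O)/C(C)=C/COC(C)=O | intermediate
6 | (2E,4S)-4-hydroxy-3,7-dimethylocta-2,6-dien-1-yl acetate | CC(C)=CC[C@H](O)/C(C)=C/COC(C)=O | intermediate
7 | (2E,4S)-3,7-dimethyl-4-(triethylsilyloxy)octa-2,6-dien-1-yl acetate | CC(C)=CC[C@H](O[Si](CC)(CC)CC)/C(C)=C/COC(C)=O | intermediate
8 | 2-(2-bromoethyl)-1,3-dioxolane | BrCCC1OCCO1 | starting material
9 | propyne | CC#C | starting material
10 | 2-(1,3-dioxolan-2-yl)ethylmagnesium bromide | Br[Mg]CCC1OCCO1 | intermediate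
11 | [(1Z)-4-(1,3-dioxolan-2-yl)-2-methylbut-1-en-1-yl]copper | [Cu]/C=C(/C)CCC1OCCO1 | intermediate
12 | 2-[(3Z)-4-iodo-3-methylbut-3-en-1-yl]-1,3-dioxolane | I/C=C(/C)CCC1OCCO1 | intermediate
13 | [(1Z)-4-(1,3-dioxolan-2-yl)-2-methylbut-1-en-1-yl]lithium | [Li]/C=C(/C)CCC1OCCO1 | intermediate
14 | [(1Z)-4-(1,3-dioxolan-2-yl)-2-methylbut-1-en-1-yl]zinc chloride | Cl[Zn]/C=C(/C)CCC1OCCO1 | intermediate
15 | {[(5S,6E,9Z)-12-(1,3-dioxolan-2-yl)-2,6,10-trimethyldodeca-2,6,9-trien-5-yl]oxy}triethylsilane | CC(C)=CC[C@H](O[Si](CC)(CC)CC)/C(C)=C/C/C=C(/C)CCC1OCCO1 | intermediate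
16 | (5S,6E,9Z)-12-(1,3-dioxolan-2-yl)-2,6,10-trimethyldodeca-2,6,9-trien-5-ol | CC(C)=CC[C@H](O)/C(C)=C/C/C=C(/C)CCC1OCCO1 | intermediate
17 | N,N-dimethylacetamide dimethyl acetal | COC(C)(OC)N(C)C | starting material
18 | mixed amide acetal of 16 (one OMe of 17 replaced by the C16 oxygen) | CC(C)=CC[C@H](OC(C)(OC)N(C)C)/C(C)=C/C/C=C(/C)CCC1OCCO1 | intermediate
19 | ketene N,O-acetal of 16 (C16–O–C(=CH2)NMe2) | CC(C)=CC[C@H](OC(=C)N(C)C)/C(C)=C/C/C=C(/C)CCC1OCCO1 | intermediate
20 | (3S,4E)-3-[(2Z)-5-(1,3-dioxolan-2-yl)-3-methylpent-2-en-1-yl]-N,N,4,8-tetramethylnona-4,7-dienamide | CC(C)=CC/C=C(\C)[C@H](CC(=O)N(C)C)C/C=C(/C)CCC1OCCO1 | intermediate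
21 | (3S,4E)-3-[(2Z)-5-(1,3-dioxolan-2-yl)-3-methylpent-2-en-1-yl]-4,8-dimethylnona-4,7-dien-1-ol | CC(C)=CC/C=C(\C)[C@H](CCO)C/C=C(/C)CCC1OCCO1 | intermediate
22 | 2-[(3Z,6S,7E)-6-(2-iodoethyl)-3,7,11-trimethyldodeca-3,7,10-trien-1-yl]-1,3-dioxolane | CC(C)=CC/C=C(\C)[C@H](CCI)C/C=C(/C)CCC1OCCO1 | intermediate
23 | pent-3-yn-1-ol | CC#CCCO | starting material
24 | (E)-alkenylzirconocene chloride at C11, oxygen bound as zirconocene chloride alkoxide | Cl[Zr](OCC/C=C(\C)[Zr](Cl)(C1C=CC=C1)C1C=CC=C1)(C1C=CC=C1)C1C=CC=C1 | intermediate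
25 | (3E)-4-iodopent-3-en-1-ol | OCC/C=C(\C)I | intermediate
26 | (2E)-2,5-diiodopent-2-ene | ICC/C=C(\C)I | intermediate
27 | triethyl phosphonoacetate | CCOC(=O)CP(=O)(OCC)OCC | starting material
28 | sodio triethyl phosphonoacetate | [Na+].CCOC(=O)[CH-]P(=O)(OCC)OCC | intermediate
29 | ethyl (5E)-2-(diethoxyphosphoryl)-6-iodohept-5-enoate (racemic at C7) | CCOC(=O)C(CC/C=C(\C)I)P(=O)(OCC)OCC | intermediate
30 | C12-lithio compound from 22 (C14 arrangement unchanged) | CC(C)=CC/C=C(\C)[C@H](CC[Li])C/C=C(/C)CCC1OCCO1 | intermediate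
31 | C12-chlorozinc compound from 30 (C14 arrangement unchanged) | CC(C)=CC/C=C(\C)[C@H](CC[Zn]Cl)C/C=C(/C)CCC1OCCO1 | intermediate
32 | sodium salt of 29 | [Na+].CCOC(=O)[C-](CC/C=C(\C)I)P(=O)(OCC)OCC | intermediate
33 | sodium salt of 34 | [Na+].CC(C)=CC/C=C(\C)[C@H](CC/C(C)=C/CC[C-](C(=O)OCC)P(=O)(OCC)OCC)C/C=C(/C)CCC1OCCO1 | intermediate
34 | ethyl (5E,9R,10E)-2-(diethoxyphosphoryl)-9-[(2Z)-5-(1,3-dioxolan-2-yl)-3-methylpent-2-en-1-yl]-6,10,14-trimethylpentadeca-5,10,13-trienoate (epimers at C7) | CC(C)=CC/C=C(\C)[C@H](CC/C(C)=C/CCC(C(=O)OCC)P(=O)(OCC)OCC)C/C=C(/C)CCC1OCCO1 | intermediate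
35 | ethyl (5E,9R,10E)-2-(diethoxyphosphoryl)-6,10,14-trimethyl-9-[(2Z)-3-methyl-6-oxohex-2-en-1-yl]pentadeca-5,10,13-trienoate (epimers at C7) | CC(C)=CC/C=C(\C)[C@H](CC/C(C)=C/CCC(C(=O)OCC)P(=O)(OCC)OCC)C/C=C(/C)CCC=O | intermediate
36 | ethyl (1E,5Z,8R,11E)-5,11-dimethyl-8-[(2E)-6-methylhepta-2,5-dien-2-yl]cyclotetradeca-1,5,11-triene-1-carboxylate | CC(C)=CC/C=C(\C)[C@H]1C/C=C(/C)CC/C=C(/C(=O)OCC)CC/C=C(\C)CC1 | intermediate
37 | [(1E,5Z,8R,11E)-5,11-dimethyl-8-[(2E)-6-methylhepta-2,5-dien-2-yl]cyclotetradeca-1,5,11-trien-1-yl]methanol (CNP0355114.1) | CC(C)=CC/C=C(\C)[C@H]1C/C=C(/C)CC/C=C(/CO)CC/C=C(\C)CC1 | target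

**Total step count:** 17 steps.
**Longest linear sequence:** 13 steps (1, 2, 3, 4, 6, 7, 8, 9, 10, 14, 15, 16, 17). The C2–C6 arm (step 5) and the C7–C11 arm (steps 11–13) are made in parallel.

**Three steps most likely to fail**

*Step 16 (macrocyclic HWE).*
- What may go wrong: even at high dilution, ring closure may be slower than intermolecular olefination and base-induced self-condensation of the aldehyde. The strain of the forming ring may also erode E selectivity at the trisubstituted enoate, at a stage where the wrong geometry cannot be recycled.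
- Fallback: set the C6=C7 geometry in the open chain and close the ring at C11–C12 instead. The fallback sets out from iodide 22.
- E2 elimination with KOt-Bu in THF at 0 °C would give 2-[(3Z,6S,7E)-6-ethenyl-3,7,11-trimethyldodeca-3,7,10-trien-1-yl]-1,3-dioxolane F1.
- PPTS in wet acetone would free (4Z,7S,8E)-7-ethenyl-4,8,12-trimethyltrideca-4,8,11-trienal F2.
- Intermolecular HWE of F2 with phosphonate 29 (LiCl, DBU, MeCN) would give ethyl (2E,6Z,9S,10E)-9-ethenyl-2-[(3E)-4-iodopent-3-en-1-yl]-6,10,14-trimethylpentadeca-2,6,10,13-tetraenoate F3. Its geometrical isomers can be separated before any ring exists.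
- 9-BBN-H should hydroborate only the monosubstituted vinyl group to give the B-alkyl-9-BBN adduct F4.
- Slow addition of F4 to PdCl2(dppf), AsPh3 and Cs2CO3 in DMF–THF–H2O would close the ring by B-alkyl Suzuki–Miyaura macrocyclisation. The route is rejoined at ester 36.

*Step 14 (sp3–sp2 coupling with the phosphonate partner).*
- What may go wrong: proton transfer from incompletely deprotonated phosphonoacetate to the organozinc, slow transmetalation when the chelating enolate occupies palladium, β-hydride elimination of the alkylpalladium species, or side reactions during the exchange.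
- Fallback: couple a partner without the acidic group and attach the phosphonoacetate afterwards. The fallback sets out from 25 and 22.
- Silylation of 25 (TBSCl, imidazole) would give tert-butyl{[(3E)-4-iodopent-3-en-1-yl]oxy}dimethylsilane F5.
- Alkylzinc 31, made from 22 as in step 14, would be coupled with F5 under PdCl2(dppf) to give tert-butyl{[(3E,7R,8E)-7-[(2Z)-5-(1,3-dioxolan-2-yl)-3-methylpent-2-en-1-yl]-4,8,12-trimethyltrideca-3,8,11-trien-1-yl]oxy}dimethylsilane F6.
- TBAF would give (3E,7R,8E)-7-[(2Z)-5-(1,3-dioxolan-2-yl)-3-methylpent-2-en-1-yl]-4,8,12-trimethyltrideca-3,8,11-trien-1-ol F7.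
- Appel iodination would give 2-[(3Z,6R,7E)-6-[(3E)-6-iodo-3-methylhex-3-en-1-yl]-3,7,11-trimethyldodeca-3,7,10-trien-1-yl]-1,3-dioxolane F8.
- Alkylation of sodio phosphonoacetate 28 with F8 would rejoin the route at 34.

*Step 1 (linear prenylation).*
- What may go wrong: attack through the γ-carbon of the prenyl metal, competing attack on the acetate, and poor reproducibility in preparing activated barium.
- Fallback: use an allyl nucleophile that has no α/γ ambiguity and already sets C16, then complete the prenyl terminus by metathesis. The fallback sets out from aldehyde 1.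
- Brown allylation uses B-allyldiisopinocampheylborane made from (−)-B-methoxydiisopinocampheylborane and allylmagnesium bromide (Et2O, −78 °C), with an ethanolamine work-up to keep the acetate. It is expected to give (2E,4S)-4-hydroxy-3-methylhepta-2,6-dien-1-yl acetate F9, with the sense of induction checked as in step 3.
- Cross-metathesis of F9 with excess 2-methylbut-2-ene (second-generation Grubbs catalyst, CH2Cl2, 40 °C) should convert only the monosubstituted olefin. The route is rejoined at carbinol 6, and steps 2 and 3 are no longer needed.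

**Further compounds**
F1 | step 16 | 2-[(3Z,6S,7E)-6-ethenyl-3,7,11-trimethyldodeca-3,7,10-trien-1-yl]-1,3-dioxolane | CC(C)=CC/C=C(\C)[C@H](C=C)C/C=C(/C)CCC1OCCO1
F2 | step 16 | (4Z,7S,8E)-7-ethenyl-4,8,12-trimethyltrideca-4,8,11-trienal | CC(C)=CC/C=C(\C)[C@H](C=C)C/C=C(/C)CCC=O
F3 | step 16 | ethyl (2E,6Z,9S,10E)-9-ethenyl-2-[(3E)-4-iodopent-3-en-1-yl]-6,10,14-trimethylpentadeca-2,6,10,13-tetraenoate | CC(C)=CC/C=C(\C)[C@H](C=C)C/C=C(/C)CC/C=C(/C(=O)OCC)CC/C=C(\C)I
F4 | step 16 | B-alkyl-9-BBN adduct of F3 (boron on C12) | CC(C)=CC/C=C(\C)[C@H](CCB1C2CCCC1CCC2)C/C=C(/C)CC/C=C(/C(=O)OCC)CC/C=C(\C)I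
F5 | step 14 | tert-butyl{[(3E)-4-iodopent-3-en-1-yl]oxy}dimethylsilane | CC(C)(C)[Si](C)(C)OCC/C=C(\C)I
F6 | step 14 | tert-butyl{[(3E,7R,8E)-7-[(2Z)-5-(1,3-dioxolan-2-yl)-3-methylpent-2-en-1-yl]-4,8,12-trimethyltrideca-3,8,11-trien-1-yl]oxy}dimethylsilane | CC(C)=CC/C=C(\C)[C@H](CC/C(C)=C/CCO[Si](C)(C)C(C)(C)C)C/C=C(/C)CCC1OCCO1
F7 | step 14 | (3E,7R,8E)-7-[(2Z)-5-(1,3-dioxolan-2-yl)-3-methylpent-2-en-1-yl]-4,8,12-trimethyltrideca-3,8,11-trien-1-ol | CC(C)=CC/C=C(\C)[C@H](CC/C(C)=C/CCO)C/C=C(/C)CCC1OCCO1
F8 | step 14 | 2-[(3Z,6R,7E)-6-[(3E)-6-iodo-3-methylhex-3-en-1-yl]-3,7,11-trimethyldodeca-3,7,10-trien-1-yl]-1,3-dioxolane | CC(C)=CC/C=C(\C)[C@H](CC/C(C)=C/CCI)C/C=C(/C)CCC1OCCO1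
F9 | step 1 | (2E,4S)-4-hydroxy-3-methylhepta-2,6-dien-1-yl acetate | C=CC[C@H](O)/C(C)=C/COC(C)=O
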